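## Retrosynthetic overview

(Side-chain carbons are primed; C1' is attached to ring carbon C5.)

1. Target acid ⇐ its methyl ester ⇐ a SnCl4-promoted peroxycarbenium–alkene [3+2] annulation (stepwise, formal cycloaddition: C5–C4 bond, then C3–O bond) between a triethylsilyl peroxyketal and methyl 3-methylbut-3-enoate.
2. Silyl peroxyketal ⇐ ozonolysis in methanol, then O-silylation, of (4S,6R)-2,4,6-trimethyl-14-phenyltetradec-1-ene.
3. That alkene ⇐ Cu-catalysed SN2 coupling (inversion) of the tosylate of (S)-10-phenyldecan-2-ol with the Grignard reagent of (R)-5-chloro-2,4-dimethylpent-1-ene.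
4. Stereocentres: C4' comes from (S)-propylene oxide (inverted once) and C2' from (S)-1-bromo-3-chloro-2-methylpropane. C3 and C5 are created together in the annulation with only the side-chain centres as bias, so the (3R,5R) isomer must be separated from its three ring diastereomers.
5. Ring order: the phenyl ring is bought; the 1,2-dioxolane is the only ring formed, in step 7 of 8.

Assumption: (7-bromoheptyl)benzene, (S)-propylene oxide, (S)-1-bromo-3-chloro-2-methylpropane, isopropenylmagnesium bromide solution and methyl 3-methylbut-3-enoate are catalogue compounds; the target SMILES is read as (3R,5R,2'S,4'R).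

## Route

Step 1
Reactants: 1 (7-bromoheptyl)benzene; 2 (S)-propylene oxide [(2S)-2-methyloxirane]
Product: 4 (2S)-10-phenyldecan-2-ol, via 7-phenylheptylmagnesium bromide 3 (not isolated)
Conditions: Mg, THF, 40 °C; then CuI (10 mol%), 2 (1.2 equiv), THF, −30 → 0 °C; aq. NH4Cl
Reagents that add atoms: none
Why: Cu-catalysed Grignard opening of the epoxide occurs at the unsubstituted CH2 in an SN2 sense, so the bought (S) carbinol centre is carried over untouched.

Step 2
Reactants: 4 (2S)-10-phenyldecan-2-ol
Product: 5 (2S)-10-phenyldecan-2-yl 4-methylbenzenesulfonate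
Conditions: TsCl (1.5 equiv), pyridine, 0 °C → rt
Reagents that add atoms: 4-methylbenzenesulfonyl chloride (TsCl), Cc1ccc(cc1)S(=O)(=O)Cl
Why: Tosylation takes place at oxygen, so the secondary alcohol becomes a leaving group with its C–O stereocentre unchanged.

Step 3
Reactants: 6 (2S)-1-bromo-3-chloro-2-methylpropane; 7 isopropenylmagnesium bromide
Product: 8 (4R)-5-chloro-2,4-dimethylpent-1-ene
Conditions: 7 (1.3 equiv), Li2CuCl4 (3 mol%), THF, 0 °C → rt; careful distillation
Reagents that add atoms: none
Why: Kochi-type Cu-catalysed sp2–sp3 cross-coupling occurs at the primary C–Br bond much faster than at C–Cl, and the bought methyl stereocentre is a spectator (its descriptor changes from S to R only through CIP priorities).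

Step 4
Reactants: 8 (4R)-5-chloro-2,4-dimethylpent-1-ene; 5 (2S)-10-phenyldecan-2-yl 4-methylbenzenesulfonate
Product: 10 (4S,6R)-2,4,6-trimethyl-14-phenyltetradec-1-ene, via (2R)-2,4-dimethylpent-4-enylmagnesium chloride 9 (not isolated)
Conditions: 8, Mg (cat. I2), THF, reflux; then 5, CuI (10 mol%), TMEDA (20 mol%), LiOMe (1 equiv), THF, 0 °C
Reagents that add atoms: none
Why: Cu-catalysed alkyl–alkyl coupling of the primary Grignard reagent with the unactivated secondary tosylate is an SN2 displacement with clean inversion, which turns the (S) carbinol carbon into the (6R) methyl-bearing centre and completes the anti-1,3-dimethyl array.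

Step 5
Reactants: 10 (4S,6R)-2,4,6-trimethyl-14-phenyltetradec-1-ene
Product: 12 (4S,6R)-2-hydroperoxy-2-methoxy-4,6-dimethyl-14-phenyltetradecane (C2 epimers), via carbonyl oxide 11 (not isolated)
Conditions: O3, CH2Cl2/MeOH (4:1), NaHCO3, Sudan Red end point, −78 °C; N2 purge; concentrate below 20 °C
Reagents that add atoms: ozone, [O-][O+]=O; methanol, CO
Why: In this Criegee ozonolysis in a participating solvent, ozone cleaves only the 1,1-disubstituted alkene, the primary ozonide fragments mainly to formaldehyde and the more substituted carbonyl oxide 11, and methanol traps 11 as the hydroperoxy ketal; the new ketal centre is an inconsequential epimer mixture because it becomes sp2 again in step 7.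

Step 6
Reactants: 12 (4S,6R)-2-hydroperoxy-2-methoxy-4,6-dimethyl-14-phenyltetradecane
Product: 13 triethyl{[(4S,6R)-2-methoxy-4,6-dimethyl-14-phenyltetradecan-2-yl]peroxy}silane (C2 epimers)
Conditions: Et3SiCl (1.3 equiv), imidazole (2 equiv), DMF, 0 °C
Reagents that add atoms: chlorotriethylsilane, CC[Si](Cl)(CC)CC
Why: O-silylation of the hydroperoxide under mildly basic conditions leaves the acid-sensitive ketal intact and gives a peroxyketal that ionises selectively at the methoxy group; no stereocentre is affected.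

Step 7
Reactants: 13 triethyl{[(4S,6R)-2-methoxy-4,6-dimethyl-14-phenyltetradecan-2-yl]peroxy}silane; 14 methyl 3-methylbut-3-enoate
Product: 16 methyl 2-[(3R,5R)-5-[(2S,4R)-2,4-dimethyl-12-phenyldodecyl]-3,5-dimethyl-1,2-dioxolan-3-yl]acetate, via silylperoxycarbenium ion 15 (not isolated)
Conditions: SnCl4 (1.1 equiv), 14 (3 equiv), CH2Cl2, −78 °C, 2 h; aq. NaHCO3; SiO2, then preparative HPLC
Reagents that add atoms: none
Why: In this peroxycarbenium–alkene [3+2] annulation (a stepwise formal cycloaddition), SnCl4 ionises the methoxy group to 15, the CH2 terminus of the alkene attacks it and the resulting tertiary cation is closed by the silylperoxy oxygen with loss of the silyl group; C3 and C5 are both set here with only the C2'/C4' methyl centres as bias, so a near-statistical mixture is expected and the (3R,5R) isomer is isolated from its three C3/C5 diastereomers.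

Step 8
Reactants: 16 methyl 2-[(3R,5R)-5-[(2S,4R)-2,4-dimethyl-12-phenyldodecyl]-3,5-dimethyl-1,2-dioxolan-3-yl]acetate
Product: 17 2-[(3R,5R)-5-[(2S,4R)-2,4-dimethyl-12-phenyldodecyl]-3,5-dimethyl-1,2-dioxolan-3-yl]acetic acid (CNP0188135.5)
Conditions: LiOH·H2O (3 equiv), THF/H2O (3:1), 0 °C → rt; then cold 1 M HCl to pH 3
Reagents that add atoms: lithium hydroxide, [Li+].[OH-]
Why: Saponification cleaves only the methyl ester, because the fully substituted dialkyl peroxide has no α-hydrogen and therefore no Kornblum–DeLaMare pathway in cold aqueous hydroxide; no stereocentre is touched.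

## Compound list

1 | (7-bromoheptyl)benzene | BrCCCCCCCc1ccccc1 | starting material
2 | (S)-propylene oxide, (2S)-2-methyloxirane | C[C@H]1CO1 | starting material
3 | 7-phenylheptylmagnesium bromide (formed in situ) | Br[Mg]CCCCCCCc1ccccc1 | intermediate
4 | (2S)-10-phenyldecan-2-ol | C[C@H](O)CCCCCCCCc1ccccc1 | intermediate
5 | (2S)-10-phenyldecan-2-yl 4-methylbenzenesulfonate | C[C@H](OS(=O)(=O)c1ccc(C)cc1)CCCCCCCCc1ccccc1 | intermediate
6 | (2S)-1-bromo-3-chloro-2-methylpropane | ClC[C@H](C)CBr | starting material
7 | isopropenylmagnesium bromide (prop-1-en-2-ylmagnesium bromide, THF solution) | C=C(C)[Mg]Br | starting material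
8 | (4R)-5-chloro-2,4-dimethylpent-1-ene | ClC[C@H](C)CC(C)=C | intermediate
9 | [(2R)-2,4-dimethylpent-4-en-1-yl]magnesium chloride (formed in situ) | Cl[Mg]C[C@H](C)CC(C)=C | intermediate
10 | (4S,6R)-2,4,6-trimethyl-14-phenyltetradec-1-ene | C[C@H](CCCCCCCCc1ccccc1)C[C@H](C)CC(C)=C | intermediate
11 | carbonyl oxide of (4S,6R)-4,6-dimethyl-14-phenyltetradecan-2-one (formed in situ) | C[C@H](CCCCCCCCc1ccccc1)C[C@H](C)CC(C)=[O+][O-] | intermediate
12 | (4S,6R)-2-hydroperoxy-2-methoxy-4,6-dimethyl-14-phenyltetradecane (C2 epimers) | C[C@H](CCCCCCCCc1ccccc1)C[C@H](C)CC(C)(OC)OO | intermediate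
13 | triethyl{[(4S,6R)-2-methoxy-4,6-dimethyl-14-phenyltetradecan-2-yl]peroxy}silane (C2 epimers) | C[C@H](CCCCCCCCc1ccccc1)C[C@H](C)CC(C)(OC)OO[Si](CC)(CC)CC | intermediate
14 | methyl 3-methylbut-3-enoate | C=C(C)CC(=O)OC | starting material
15 | (4S,6R)-4,6-dimethyl-14-phenyltetradecan-2-ylidene(triethylsilylperoxy)oxonium, the silylperoxycarbenium ion (formed in situ) | C[C@H](CCCCCCCCc1ccccc1)C[C@H](C)CC(C)=[O+]O[Si](CC)(CC)CC | intermediate
16 | methyl 2-[(3R,5R)-5-[(2S,4R)-2,4-dimethyl-12-phenyldodecyl]-3,5-dimethyl-1,2-dioxolan-3-yl]acetate | C[C@H](CCCCCCCCc1ccccc1)C[C@H](C)C[C@]1(C)C[C@](C)(CC(=O)OC)OO1 | intermediate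
17 | 2-[(3R,5R)-5-[(2S,4R)-2,4-dimethyl-12-phenyldodecyl]-3,5-dimethyl-1,2-dioxolan-3-yl]acetic acid | C[C@H](CCCCCCCCc1ccccc1)C[C@H](C)C[C@]1(C)C[C@](C)(CC(=O)O)OO1 | target

## Step count and risks

Total step count: 8. Longest linear sequence: 7 (steps 1, 2, 4, 5, 6, 7, 8).

**Step 7 (annulation).** The ester-bearing alkene is a weaker nucleophile than simple 2-methylalkenes, the tertiary cation can lose a proton instead of closing, and the four C3/C5 isomers are expected in a near-statistical ratio, so 16 is at best about a quarter of the dioxolane fraction. The fallback sets out from 13 and comes back at 16. Methyl 3-methylbut-2-enoate is converted with LiN(iPr)2 and Me3SiCl (THF, −78 °C) into [(1-methoxy-3-methylbuta-1,3-dien-1-yl)oxy]trimethylsilane F1. Compound 13 and F1 with catalytic Me3SiOTf in CH2Cl2 at −78 °C give, by γ-selective vinylogous Mukaiyama addition to the peroxycarbenium ion, methyl (2E,7S,9R)-3,5,7,9-tetramethyl-17-phenyl-5-[(triethylsilyl)peroxy]heptadec-2-enoate F2. Bu4NF buffered with AcOH (THF, 0 °C) frees methyl (2E,7S,9R)-5-hydroperoxy-3,5,7,9-tetramethyl-17-phenylheptadec-2-enoate F3. Et2NH in CF3CH2OH then closes the ring by 5-exo intramolecular oxa-Michael addition to give 16 with its isomers, which need the same separation. This secures the chemical yield of the ring but does not improve the selectivity.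

**Step 4 (secondary tosylate coupling).** E2 elimination and reduction of the tosylate compete, and the β-branched Grignard reagent is hindered. The fallback sets out from 8 and comes back at 10, and it makes steps 1 and 2 unnecessary beyond preparing Grignard reagent 3. Grignard reagent 9 is coupled with purchased ethyl (2S)-2-[(trifluoromethanesulfonyl)oxy]propanoate (ZnCl2 10 mol%, THF, 0 °C; SN2 with inversion at the activated α-carbon) to give ethyl (2S,4S)-2,4,6-trimethylhept-6-enoate F4. LiAlH4 (Et2O, 0 °C) gives (2S,4S)-2,4,6-trimethylhept-6-en-1-ol F5, and TsCl in pyridine gives (2S,4S)-2,4,6-trimethylhept-6-en-1-yl 4-methylbenzenesulfonate F6. Li2CuCl4-catalysed coupling of F6 with Grignard reagent 3 (THF, −20 → 0 °C) gives 10. Both C–C couplings then occur at an activated or a primary carbon.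

**Step 5 (ozonolysis in methanol).** The primary ozonide also fragments the other way, to the ketone and formaldehyde oxide, which lowers the yield of 12; over-ozonation of the arene and the lability of 12 are further risks. The fallback sets out from 10 and comes back at 12. O3 in CH2Cl2 at −78 °C followed by PPh3 gives (4S,6R)-4,6-dimethyl-14-phenyltetradecan-2-one F7 (also the by-product of step 5, so it can be recycled this way). HC(OMe)3 in MeOH with catalytic pyridinium p-toluenesulfonate gives (4S,6R)-2,2-dimethoxy-4,6-dimethyl-14-phenyltetradecane F8. Exchange with anhydrous H2O2 in Et2O (cat. p-TsOH, 0 °C) gives 12.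

## Further compounds

F1 | step 7 | [(1-methoxy-3-methylbuta-1,3-dien-1-yl)oxy]trimethylsilane | COC(O[Si](C)(C)C)=CC(C)=C
F2 | step 7 | methyl (2E,7S,9R)-3,5,7,9-tetramethyl-17-phenyl-5-[(triethylsilyl)peroxy]heptadec-2-enoate (C5 epimers) | C[C@H](CCCCCCCCc1ccccc1)C[C@H](C)CC(C)(OO[Si](CC)(CC)CC)C/C(C)=C/C(=O)OC
F3 | step 7 | methyl (2E,7S,9R)-5-hydroperoxy-3,5,7,9-tetramethyl-17-phenylheptadec-2-enoate (C5 epimers) | C[C@H](CCCCCCCCc1ccccc1)C[C@H](C)CC(C)(OO)C/C(C)=C/C(=O)OC
F4 | step 4 | ethyl (2S,4S)-2,4,6-trimethylhept-6-enoate | C[C@H](C(=O)OCC)C[C@H](C)CC(C)=C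
F5 | step 4 | (2S,4S)-2,4,6-trimethylhept-6-en-1-ol | C[C@H](CO)C[C@H](C)CC(C)=C
F6 | step 4 | (2S,4S)-2,4,6-trimethylhept-6-en-1-yl 4-methylbenzenesulfonate | C[C@H](COS(=O)(=O)c1ccc(C)cc1)C[C@H](C)CC(C)=C
F7 | step 5 | (4S,6R)-4,6-dimethyl-14-phenyltetradecan-2-one | C[C@H](CCCCCCCCc1ccccc1)C[C@H](C)CC(C)=O
F8 | step 5 | (4S,6R)-2,2-dimethoxy-4,6-dimethyl-14-phenyltetradecane | C[C@H](CCCCCCCCc1ccccc1)C[C@H](C)CC(C)(OC)OC
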